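**Retrosynthetic overview**
1. Pestalone D 15 ⇐ prenylated benzophenone 13: the formyl group goes on last, onto ring B (Vilsmeier–Haack).
2. 13 ⇐ tertiary allyl aryl ether 11 by a [3,3] shift. The key bond is the C–O bond of 11, made by adding a ring B phenol O–H of triol 9 across 3-methylbuta-1,2-diene 10 (proposed rhodium catalysis).
3. 9 ⇐ aryl ester 6 by a bromine–lithium-triggered 1,3 O→C acyl shift. The two rings are joined through the ester C–O bond between tribromophenol 2 and acid 5.
4. 2 ⇐ 3-methoxy-5-methylphenol 1 (exhaustive bromination; the third bromine is a traceless handle). 5 ⇐ 3,5-dihydroxybenzoic acid 3.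
5. No ring is built: ring A and ring B are both bought as benzene rings and are joined in step 3.

Assumption: the target has no stereocentre and its alkene carries two identical methyl groups, so it is achiral and no stereocontrol is needed.

**Step 1**
Reactants: 1 3-methoxy-5-methylphenol
Product: 2 2,4,6-tribromo-3-methoxy-5-methylphenol
Conditions: Br2 (3.05 equiv), AcOH, 15 °C → rt; aq NaHSO3 work-up
Reagents that add atoms: bromine, BrBr
Why: Electrophilic aromatic bromination: every free ring position of 1 is ortho or para to OH and OMe, so exhaustive bromination gives one product with no regiochemical question, and the bromine between the two oxygens is the handle consumed in step 4.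

**Step 2**
Reactants: 3 3,5-dihydroxybenzoic acid
Product: 5 3,5-bis(tert-butyldimethylsilyloxy)benzoic acid, via silyl ester 4 (not isolated)
Conditions: TBSCl (3.3 equiv), imidazole (7 equiv), DMF, rt; then AcOH–THF–H2O (3:1:1), rt
Reagents that add atoms: tert-butyldimethylsilyl chloride, CC(C)(C)[Si](C)(C)Cl
Why: Silyl ether formation on both phenols and the acid, followed by selective hydrolysis of the far more labile silyl ester (aryl silyl ethers survive aqueous AcOH), gives the protected acid in one operation.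

**Step 3**
Reactants: 2 2,4,6-tribromo-3-methoxy-5-methylphenol; 5 3,5-bis(tert-butyldimethylsilyloxy)benzoic acid
Product: 6 2,4,6-tribromo-3-methoxy-5-methylphenyl 3,5-bis(tert-butyldimethylsilyloxy)benzoate
Conditions: DCC (1.2 equiv), DMAP (0.2 equiv), CH2Cl2, 0 °C → rt
Reagents that add atoms: none
Why: Steglich esterification forms the ester C–O bond that joins ring A to ring B; the acidic 2,6-dibromophenol reacts well with the acylpyridinium and neither partner carries another free nucleophile.

**Step 4**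
Reactants: 6 2,4,6-tribromo-3-methoxy-5-methylphenyl 3,5-bis(tert-butyldimethylsilyloxy)benzoate
Product: 9 (3,5-dibromo-2-hydroxy-6-methoxy-4-methylphenyl)(3,5-dihydroxyphenyl)methanone, via aryllithium 7 (not isolated), via lithium phenoxide 8 (not isolated)
Conditions: n-BuLi (1.05 equiv), THF, −100 °C → −78 °C; then TBAF (2.5 equiv), −78 → 0 °C; 1 M HCl
Reagents that add atoms: none
Why: Bromine–lithium exchange is fastest at the bromine flanked by the ester oxygen and OMe (most stabilised aryllithium, no bromine ortho to lithium, so no aryne), and the ortho-lithio aryl ester collapses by an anionic Fries-type 1,3 O→C acyl shift that places the ketone between OH and OMe with the two remaining bromines flanking the methyl group; fluoride then cleaves both aryl silyl ethers.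

**Step 5**
Reactants: 9 (3,5-dibromo-2-hydroxy-6-methoxy-4-methylphenyl)(3,5-dihydroxyphenyl)methanone; 10 3-methylbuta-1,2-diene
Product: 11 (3,5-dibromo-2-hydroxy-6-methoxy-4-methylphenyl)[3-hydroxy-5-(2-methylbut-3-en-2-yloxy)phenyl]methanone
Conditions: [Rh(cod)Cl]2 (2.5 mol %), DPEphos (5 mol %), 10 (1.0 equiv), ClCH2CH2Cl, 50 °C, sealed tube
Reagents that add atoms: none
Why: Proposed new method: rhodium-catalysed branched-selective hydroalkoxylation of a 1,1-disubstituted allene with a phenol, making the tertiary allyl aryl ether (the key C–O bond) without base or leaving group; the phenol O–H adds oxidatively to monovalent rhodium, the trivalent rhodium hydride delivers H to the central allene carbon to give a 1,1-dimethylallyl rhodium aryloxide, and C–O reductive elimination from the σ-allyl bound at CH2 occurs at the tertiary terminus to release the branched ether and monovalent rhodium; only a ring B OH reacts because the ring A OH is hydrogen-bonded to the ketone and flanked by bromine, and one equivalent of 10 gives mainly the mono-ether (bis-ether is separated, unreacted 9 is recycled); closest known reaction type: rhodium/diphosphine-catalysed branched-selective addition of carboxylic acids and aliphatic alcohols to terminal allenes, and palladium-catalysed tert-prenylation of phenols with tertiary allylic carbonates.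

**Step 6**
Reactants: 11 (3,5-dibromo-2-hydroxy-6-methoxy-4-methylphenyl)[3-hydroxy-5-(2-methylbut-3-en-2-yloxy)phenyl]methanone
Product: 13 (3,5-dibromo-2-hydroxy-6-methoxy-4-methylphenyl)[3,5-dihydroxy-2-(3-methylbut-2-en-1-yl)phenyl]methanone, via dienone 12 (not isolated)
Conditions: toluene, 2,6-lutidine (0.2 equiv), 110 °C, sealed tube
Reagents that add atoms: none
Why: Aromatic Claisen rearrangement of the tertiary allyl aryl ether delivers the CH2 terminus to an ortho carbon and so gives a normal prenyl group; the meta aroyl group (acceptor, favours the adjacent ortho carbon) and the meta OH (donor, favours its para carbon) both steer to the carbon next to the ketone and away from the carbon between the oxygens, dienone 12 tautomerises to the phenol, and lutidine suppresses acid-induced ionisation of the ether.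

**Step 7**
Reactants: 13 (3,5-dibromo-2-hydroxy-6-methoxy-4-methylphenyl)[3,5-dihydroxy-2-(3-methylbut-2-en-1-yl)phenyl]methanone
Product: 15 pestalone D [2-(3,5-dibromo-2-hydroxy-6-methoxy-4-methylbenzoyl)-4,6-dihydroxy-3-(3-methylbut-2-en-1-yl)benzaldehyde], via iminium chloride 14 (not isolated)
Conditions: POCl3 (1.3 equiv), DMF (3 equiv), MeCN, 0 °C → rt; then aq NaOAc, rt
Reagents that add atoms: N,N-dimethylformamide, CN(C)C=O (formyl carbon); water, O (aldehyde oxygen)
Why: Vilsmeier–Haack formylation: the only open ring B carbon that is para to one OH and ortho to the other (the normal site of attack in resorcinols, unlike the sluggish carbon between the two oxygens) is the one next to the ketone, ring A has no free position, the trisubstituted alkene does not react with the chloroiminium salt, and buffered hydrolysis of iminium salt 14 gives the aldehyde.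

**Compound list**
1 | 3-methoxy-5-methylphenol | COc1cc(C)cc(O)c1 | starting material
2 | 2,4,6-tribromo-3-methoxy-5-methylphenol | Oc1c(Br)c(OC)c(Br)c(C)c1Br | intermediate
3 | 3,5-dihydroxybenzoic acid | OC(=O)c1cc(O)cc(O)c1 | starting material
4 | tert-butyldimethylsilyl 3,5-bis(tert-butyldimethylsilyloxy)benzoate (not isolated) | CC(C)(C)[Si](C)(C)OC(=O)c1cc(O[Si](C)(C)C(C)(C)C)cc(O[Si](C)(C)C(C)(C)C)c1 | intermediate
5 | 3,5-bis(tert-butyldimethylsilyloxy)benzoic acid | OC(=O)c1cc(O[Si](C)(C)C(C)(C)C)cc(O[Si](C)(C)C(C)(C)C)c1 | intermediate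
6 | 2,4,6-tribromo-3-methoxy-5-methylphenyl 3,5-bis(tert-butyldimethylsilyloxy)benzoate | COc1c(Br)c(C)c(Br)c(OC(=O)c2cc(O[Si](C)(C)C(C)(C)C)cc(O[Si](C)(C)C(C)(C)C)c2)c1Br | intermediate
7 | 2,4-dibromo-6-lithio-5-methoxy-3-methylphenyl 3,5-bis(tert-butyldimethylsilyloxy)benzoate (not isolated) | COc1c(Br)c(C)c(Br)c(OC(=O)c2cc(O[Si](C)(C)C(C)(C)C)cc(O[Si](C)(C)C(C)(C)C)c2)c1[Li] | intermediate
8 | lithium 2-[3,5-bis(tert-butyldimethylsilyloxy)benzoyl]-4,6-dibromo-3-methoxy-5-methylphenolate (not isolated) | COc1c(Br)c(C)c(Br)c(O[Li])c1C(=O)c1cc(O[Si](C)(C)C(C)(C)C)cc(O[Si](C)(C)C(C)(C)C)c1 | intermediate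
9 | (3,5-dibromo-2-hydroxy-6-methoxy-4-methylphenyl)(3,5-dihydroxyphenyl)methanone | COc1c(Br)c(C)c(Br)c(O)c1C(=O)c1cc(O)cc(O)c1 | intermediate
10 | 3-methylbuta-1,2-diene | CC(C)=C=C | starting material
11 | (3,5-dibromo-2-hydroxy-6-methoxy-4-methylphenyl)[3-hydroxy-5-(2-methylbut-3-en-2-yloxy)phenyl]methanone | COc1c(Br)c(C)c(Br)c(O)c1C(=O)c1cc(O)cc(OC(C)(C)C=C)c1 | intermediate
12 | 5-(3,5-dibromo-2-hydroxy-6-methoxy-4-methylbenzoyl)-3-hydroxy-6-(3-methylbut-2-en-1-yl)cyclohexa-2,4-dien-1-one (racemic, transient, not isolated) | COc1c(Br)c(C)c(Br)c(O)c1C(=O)C1=CC(O)=CC(=O)C1CC=C(C)C | intermediate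
13 | (3,5-dibromo-2-hydroxy-6-methoxy-4-methylphenyl)[3,5-dihydroxy-2-(3-methylbut-2-en-1-yl)phenyl]methanone | COc1c(Br)c(C)c(Br)c(O)c1C(=O)c1cc(O)cc(O)c1CC=C(C)C | intermediate
14 | N-{[2-(3,5-dibromo-2-hydroxy-6-methoxy-4-methylbenzoyl)-4,6-dihydroxy-3-(3-methylbut-2-en-1-yl)phenyl]methylidene}-N-methylmethanaminium chloride (not isolated) | COc1c(Br)c(C)c(Br)c(O)c1C(=O)c1c(C=[N+](C)C)c(O)cc(O)c1CC=C(C)C.[Cl-] | intermediate
15 | pestalone D, 2-(3,5-dibromo-2-hydroxy-6-methoxy-4-methylbenzoyl)-4,6-dihydroxy-3-(3-methylbut-2-en-1-yl)benzaldehyde | COc1c(Br)c(C)c(Br)c(O)c1C(=O)c1c(C=O)c(O)cc(O)c1CC=C(C)C | target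

**Step count**
Total steps: 7. Longest linear sequence: 6 (3 → 5 → 6 → 9 → 11 → 13 → 15; the branch from 1 is equally long).

**Three steps most likely to fail**

Step 5 (the proposed new reaction). It may fail through sequestration of rhodium by the chelating 2-hydroxybenzophenone unit, formation of the linear prenyl ether, or C-allylation. The fallback uses known chemistry, sets out from 9 and comes back at 11. Triol 9 is O-propargylated with 3-chloro-3-methylbut-1-yne (1.0 equiv; CuCl2 cat., DBU, MeCN, 0 °C) to give (3,5-dibromo-2-hydroxy-6-methoxy-4-methylphenyl)[3-hydroxy-5-(2-methylbut-3-yn-2-yloxy)phenyl]methanone F5. Semihydrogenation of F5 (H2 1 atm, Lindlar catalyst = Pd on CaCO3 poisoned with Pb(OAc)2, quinoline, EtOAc, rt), which leaves the aryl bromides untouched, gives 11.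

Step 4. The exchange may occur at the wrong bromine, or butyl may add to the activated aryl ester. The fallback replaces the O→C acyl shift by an intermolecular Weinreb ketone synthesis; it sets out from 2 and 5 and comes back at 9.
- Phenol 2 is capped (MOMCl, iPr2NEt, CH2Cl2) as 1,3,5-tribromo-2-methoxy-4-(methoxymethoxy)-6-methylbenzene F1.
- Acid 5 is converted (EDC·HCl, MeNHOMe·HCl, Et3N, CH2Cl2) into 3,5-bis(tert-butyldimethylsilyloxy)-N-methoxy-N-methylbenzamide F2.
- F1 with n-BuLi (THF, −78 °C) exchanges the bromine between the two ether oxygens to give [3,5-dibromo-2-methoxy-6-(methoxymethoxy)-4-methylphenyl]lithium F3.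
- F3 adds to F2 and gives, after aqueous work-up, [3,5-bis(tert-butyldimethylsilyloxy)phenyl][3,5-dibromo-2-methoxy-6-(methoxymethoxy)-4-methylphenyl]methanone F4.
- HCl in MeOH (40 °C) removes the methoxymethyl and both silyl groups and gives 9.

Step 7. The formyl group may enter between the two hydroxyls, the crowded site next to the aroyl group may be too slow, or acid may cyclise the ortho-prenyl phenol to a chroman. The fallback moves the formylation ahead of the prenyl relay; it sets out from 9 and comes back at 15 (ArCO = 3,5-dibromo-2-hydroxy-6-methoxy-4-methylbenzoyl).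
- Triol 9 is mono-acetylated (Ac2O 1.0 equiv, pyridine, CH2Cl2, 0 °C; 9 and diacetate recycled) to 3-(ArCO)-5-hydroxyphenyl acetate F6.
- Vilsmeier–Haack formylation (POCl3, DMF, 0 °C; cold aq NaOAc) has no alkene to damage and goes para to the only free ring B OH. It passes through N-{[2-acetoxy-6-(ArCO)-4-hydroxyphenyl]methylidene}-N-methylmethanaminium chloride F7 to 3-(ArCO)-2-formyl-5-hydroxyphenyl acetate F8.
- The free OH of F8 is tert-prenylated by the known palladium method (Pd(PPh3)4, methyl 2-methylbut-3-en-2-yl carbonate, THF, 0 °C) to 3-(ArCO)-2-formyl-5-(2-methylbut-3-en-2-yloxy)phenyl acetate F9.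
- Because the oxygen next to the aldehyde is acetylated, there is no salicylaldehyde hydrogen-bond chelate to pull the Claisen shift to the carbon between the oxygens. Heating (toluene, 110 °C) gives, through dienone 5-(ArCO)-6-formyl-4-(3-methylbut-2-en-1-yl)-3-oxocyclohexa-1,5-dien-1-yl acetate F10, 3-(ArCO)-2-formyl-5-hydroxy-4-(3-methylbut-2-en-1-yl)phenyl acetate F11. The regiochemistry of this shift is argued from substituent effects and would need to be confirmed.
- Neutral deacetylation of F11 (NH4OAc, aqueous MeOH, rt) gives 15.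

**Further compounds**
F1 | step 4 | 1,3,5-tribromo-2-methoxy-4-(methoxymethoxy)-6-methylbenzene | COCOc1c(Br)c(OC)c(Br)c(C)c1Br
F2 | step 4 | 3,5-bis(tert-butyldimethylsilyloxy)-N-methoxy-N-methylbenzamide | CON(C)C(=O)c1cc(O[Si](C)(C)C(C)(C)C)cc(O[Si](C)(C)C(C)(C)C)c1
F3 | step 4 | [3,5-dibromo-2-methoxy-6-(methoxymethoxy)-4-methylphenyl]lithium | [Li]c1c(OC)c(Br)c(C)c(Br)c1OCOC
F4 | step 4 | [3,5-bis(tert-butyldimethylsilyloxy)phenyl][3,5-dibromo-2-methoxy-6-(methoxymethoxy)-4-methylphenyl]methanone | COCOc1c(Br)c(C)c(Br)c(OC)c1C(=O)c1cc(O[Si](C)(C)C(C)(C)C)cc(O[Si](C)(C)C(C)(C)C)c1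
F5 | step 5 | (3,5-dibromo-2-hydroxy-6-methoxy-4-methylphenyl)[3-hydroxy-5-(2-methylbut-3-yn-2-yloxy)phenyl]methanone | COc1c(Br)c(C)c(Br)c(O)c1C(=O)c1cc(O)cc(OC(C)(C)C#C)c1
F6 | step 7 | 3-(3,5-dibromo-2-hydroxy-6-methoxy-4-methylbenzoyl)-5-hydroxyphenyl acetate | COc1c(Br)c(C)c(Br)c(O)c1C(=O)c1cc(O)cc(OC(C)=O)c1
F7 | step 7 | N-{[2-acetoxy-6-(3,5-dibromo-2-hydroxy-6-methoxy-4-methylbenzoyl)-4-hydroxyphenyl]methylidene}-N-methylmethanaminium chloride | COc1c(Br)c(C)c(Br)c(O)c1C(=O)c1cc(O)cc(OC(C)=O)c1C=[N+](C)C.[Cl-]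
F8 | step 7 | 3-(3,5-dibromo-2-hydroxy-6-methoxy-4-methylbenzoyl)-2-formyl-5-hydroxyphenyl acetate | COc1c(Br)c(C)c(Br)c(O)c1C(=O)c1cc(O)cc(OC(C)=O)c1C=O
F9 | step 7 | 3-(3,5-dibromo-2-hydroxy-6-methoxy-4-methylbenzoyl)-2-formyl-5-(2-methylbut-3-en-2-yloxy)phenyl acetate | COc1c(Br)c(C)c(Br)c(O)c1C(=O)c1cc(OC(C)(C)C=C)cc(OC(C)=O)c1C=O
F10 | step 7 | 5-(3,5-dibromo-2-hydroxy-6-methoxy-4-methylbenzoyl)-6-formyl-4-(3-methylbut-2-en-1-yl)-3-oxocyclohexa-1,5-dien-1-yl acetate | COc1c(Br)c(C)c(Br)c(O)c1C(=O)C1=C(C=O)C(OC(C)=O)=CC(=O)C1CC=C(C)C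
F11 | step 7 | 3-(3,5-dibromo-2-hydroxy-6-methoxy-4-methylbenzoyl)-2-formyl-5-hydroxy-4-(3-methylbut-2-en-1-yl)phenyl acetate | COc1c(Br)c(C)c(Br)c(O)c1C(=O)c1c(CC=C(C)C)c(O)cc(OC(C)=O)c1C=O
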